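The easy step comes first: subtract impurity from initiator to count the living ends.

| flask | free monomer | initiator | impurity | remark | time |
|---|---|---|---|---|---|
| Sunday's | 0.32 M | 16 mM | 2.6 mM | a single well-mixed tank run continuously and read at steady state, 20 min in it on average |  |
| Tuesday's | 0.32 M (fed, over 10.0 min) | 16 mM | 2.6 mM | a stirred flask in which free monomer is dosed at a steady rate over 10.0 min without added volume, worked up at 20 min | 20 min |
| Saturday's | 0.32 M | 16 mM | 2.6 mM | one stirred flow tank at steady state, fed with the mixture as stated, mean residence time 100 min |  |
| Thursday's | 0.32 M | 16 mM | 2.6 mM | a closed flask charged with all of it at once and left for 20 min | 20 min |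

- the stated concentrations are those of everything mixed, before any reaction; amounts are the same in each set-up
- the feed brings no volume worth counting
- run time (Tuesday's): 20 min

    free monomer + initiator → living end + monomer in chains (k1 = 3.58 /M/min)
    free monomer + living end → monomer in chains + living end, rate k2*[living end]*[free monomer] (k2 = 4.37 /M/min)
    free monomer → uncatalysed product (k3 = 0.00150 /min)
    initiator + impurity → spent initiator (k4 = 1520 /M/min)

- order of the set-ups by the amount of monomer in chains at the outlet or at the end, in percent of the free monomer put in, highest first (Sunday's / Tuesday's / Saturday's / Thursday's)
- amount of monomer in chains at the outlet or at the end, in percent of the free monomer put in, Sunday's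
- amount of monomer in chains at the outlet or at the end, in percent of the free monomer put in, Tuesday's
- amount of monomer in chains at the outlet or at the end, in percent of the free monomer put in, Saturday's
- amount of monomer in chains at the outlet or at the end, in percent of the free monomer put in, Thursday's

1. In Thursday's flask, impurity meeting initiator at its charge has a half-life of 0.0285 min, while initiator meeting free monomer has one of 0.605 min. Because the impurity step is faster, I count [living end] as [initiator] minus [impurity], 13.4 mM, and I assume that figure for the other set-ups too.
2. Free monomer then decays pseudo-first-order. 16.7 min is the monomer lifetime, one over the growth constant times [living end] plus the uncatalysed constant.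
3. I count the lifetimes n in the contact time. With the lifetime held constant, a closed flask leaves e to the minus n of its free monomer and a tank leaves one over one plus n. Chains take 97.5% of what reacts, the selectivity.
4. Thursday's flask gets 1.20 lifetimes, so I expect 68.1%. Sunday's tank gets the same count but 53.2%. Saturday's tank gets 6.01 lifetimes and 83.6%. Tuesday's dose, 0.601 lifetimes long, gives 57.3%.
5. Leave the contact times as they stand, since my counts rest on them.
6. The forecast gives 52.9%, 57%, 83.5% and 67.8% for Sunday's, Tuesday's, Saturday's and Thursday's, ranks them Saturday's > Thursday's > Tuesday's > Sunday's, and reasons that “the 100 min tank wins on residence time”.
7. The simulation gives 52.9%, 56.9%, 83.5% and 67.9% in that order, which ranks them Saturday's > Thursday's > Tuesday's > Sunday's.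

In Thursday's flask the impurity step ran on the charge, initiator's half-life by that step alone being 0.18 min, shorter than the run, and growth ran on the living ends through what I count as 1.20 lifetimes, while the uncatalysed step made 1.76% of the free monomer charged into uncatalysed product. Sunday's tank at ten times its residence time counts 12.0 lifetimes, so one over one plus that count, with the share 97.5%, gives 90.0% monomer in chains, and that run reads 89.9%.

Its constants were set for the occasion; the run is a simulation.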